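The route rests on disconnecting the C4–C4a bond of the pyranone C ring. While C8 is unsubstituted, the A ring (O1, O5 and O7 around the C6 prenyl group) derives from an aryl ether with a mirror plane through C6 and C8a. The two carbons ortho to O1 are therefore equivalent. The precursor is acid 10, an (S)-3-aryloxy-3-phenylpropanoic acid carrying two MOM ethers and the prenyl group, with C2 already set by Mitsunobu inversion. Its intramolecular Friedel–Crafts acylation closes the C ring and fixes the 6-prenyl/8-H pattern in one operation. MOM removal and C8 benzylation with an o-quinone methide from 3-methylphloroacetophenone complete the target.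

Key step: step 7

Remark on the chemistry: flavanone numbering (O1, C2–C4, C4a, C5–C8, C8a) is used throughout. The only stereocentre of the target, C2, is S. Compounds 8 (enantiopure) and 14 are assumed to be purchased.

**Step 1**
Reactants: 1 phloroglucinol
Product: 2 5-[(triisopropylsilyl)oxy]benzene-1,3-diol
Conditions: 1 (3 equiv), TIPSCl (1 equiv), imidazole (1.2 equiv), DMF, 0 °C → rt; aqueous wash
Reagents that add atoms: triisopropylsilyl chloride, CC(C)[Si](Cl)(C(C)C)C(C)C
Why: Imidazole-promoted O-silylation of a phenol; the excess of the cheap, water-soluble triol should hold the reaction at the mono-ether, and the surplus is washed out with water.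

**Step 2**
Reactants: 2 5-[(triisopropylsilyl)oxy]benzene-1,3-diol
Product: 3 [3,5-bis(methoxymethoxy)phenoxy]triisopropylsilane
Conditions: MOMCl (2.6 equiv), i-Pr2NEt (3 equiv), CH2Cl2, 0 °C → rt
Reagents that add atoms: chloromethyl methyl ether, COCCl
Why: Exhaustive O-alkylation (Williamson type) of the two remaining phenols under amine base leaves the aryl TIPS ether intact and installs the two directing groups needed in step 3.

**Step 3**
Reactants: 3 [3,5-bis(methoxymethoxy)phenoxy]triisopropylsilane; 4 prenyl bromide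
Product: 6 [3,5-bis(methoxymethoxy)-4-(3-methylbut-2-enyl)phenoxy]triisopropylsilane, via {2,6-bis(methoxymethoxy)-4-[(triisopropylsilyl)oxy]phenyl}lithium 5 (not isolated)
Conditions: n-BuLi (1.15 equiv), THF, 0 °C, 1 h; then 4 (1.3 equiv), −78 °C → rt
Reagents that add atoms: none
Why: Directed ortho-metalation followed by SN2 alkylation: the carbon flanked by both MOM ethers is activated cooperatively, the carbons next to the bulky, poorly coordinating OTIPS group are shielded, and lithium para to the silyl ether cannot trigger an O→C silyl shift, so 5 should form only at the future C6 and attack the primary carbon of 4.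

**Step 4**
Reactants: 6 [3,5-bis(methoxymethoxy)-4-(3-methylbut-2-enyl)phenoxy]triisopropylsilane
Product: 7 3,5-bis(methoxymethoxy)-4-(3-methylbut-2-enyl)phenol
Conditions: TBAF (1.1 equiv), AcOH (1.1 equiv), THF, 0 °C
Reagents that add atoms: none
Why: Fluoride-induced cleavage of an aryl silyl ether, buffered with acetic acid; MOM ethers and the prenyl alkene are inert to fluoride.

**Step 5**
Reactants: 7 3,5-bis(methoxymethoxy)-4-(3-methylbut-2-enyl)phenol; 8 ethyl (R)-3-hydroxy-3-phenylpropanoate
Product: 9 ethyl (3S)-3-[3,5-bis(methoxymethoxy)-4-(3-methylbut-2-enyl)phenoxy]-3-phenylpropanoate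
Conditions: 8 (1.5 equiv), PPh3 (1.6 equiv), DIAD (1.6 equiv, slow addition), toluene, 0 °C → rt
Reagents that add atoms: none
Why: Mitsunobu etherification: the unhindered phenol displaces the alkoxyphosphonium ion by SN2 with inversion, turning the (R)-carbinol carbon into the (S)-configured future C2, while the β-ester disfavours benzylic ionisation and competing dehydration consumes only the cheap alcohol used in excess.

**Step 6**
Reactants: 9 ethyl (3S)-3-[3,5-bis(methoxymethoxy)-4-(3-methylbut-2-enyl)phenoxy]-3-phenylpropanoate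
Product: 10 (3S)-3-[3,5-bis(methoxymethoxy)-4-(3-methylbut-2-enyl)phenoxy]-3-phenylpropanoic acid
Conditions: LiOH·H2O (2 equiv), THF/H2O 3:1, 0 °C; then cold 0.5 M HCl to pH 4
Reagents that add atoms: lithium hydroxide (aqueous), [Li+].[OH-]
Why: Saponification (BAc2): hydroxide attack at the ester carbonyl at 0 °C is far faster than α-deprotonation, and the carboxylate formed no longer undergoes E1cB loss of the aryloxide, so the C–O bond at the stereocentre is not touched.

**Step 7**
Reactants: 10 (3S)-3-[3,5-bis(methoxymethoxy)-4-(3-methylbut-2-enyl)phenoxy]-3-phenylpropanoic acid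
Product: 12 (2S)-5,7-bis(methoxymethoxy)-6-(3-methylbut-2-enyl)-2-phenyl-2,3-dihydrochromen-4-one, via (3S)-3-[3,5-bis(methoxymethoxy)-4-(3-methylbut-2-enyl)phenoxy]-3-phenylpropanoyl chloride 11 (not isolated)
Conditions: 1-chloro-N,N,2-trimethylprop-1-en-1-amine (1.05 equiv), CH2Cl2, 0 °C, 1 h; then 2,6-di-tert-butyl-4-methylpyridine (1.5 equiv), (CF3)2CHOH/CH2Cl2 4:1 (0.02 M), 0 °C → rt
Reagents that add atoms: none
Why: The chloroenamine turns 10 into acid chloride 11 without releasing acid or needing base, hydrogen bonding from HFIP polarises the C–Cl bond to an acylium-like electrophile, the ring carbon ortho to O1 and para to a MOM ether attacks it, and the Wheland intermediate gives its proton to the hindered pyridine (electrophilic aromatic substitution). The closest known reaction type is the intramolecular Friedel–Crafts acylation of 3-aryloxypropanoyl chlorides to chroman-4-ones, including its HFIP-promoted form that needs no Lewis acid. The six-membered pyranone (O1–C2–C3–C4–C4a–C8a) closes by 6-exo-trig attack at the acyl carbon, forming the C4–C4a bond. No stereocentre is formed; C2 from step 5 is a spectator whose C–O and C–H bonds are not touched, so the S configuration is carried through. Regioselectivity is not needed, because the mirror plane of the aryl group through C6 and C8a makes the two carbons ortho to O1 equivalent, and either closure gives the same 6-prenyl flavanone with C8 free. What is needed is chemoselectivity for closure over β-elimination of the aryloxide and over acid damage, and this is secured by the very nucleophilic trioxygenated ring, high dilution and low temperature, the absence of any base able to deprotonate C3, and the pyridine buffer, which removes the HCl that would otherwise cleave the MOM ethers, add to the prenyl alkene or ionise the benzylic C2–O bond.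

**Step 8**
Reactants: 12 (2S)-5,7-bis(methoxymethoxy)-6-(3-methylbut-2-enyl)-2-phenyl-2,3-dihydrochromen-4-one
Product: 13 (2S)-5,7-dihydroxy-6-(3-methylbut-2-enyl)-2-phenyl-2,3-dihydrochromen-4-one (6-prenylpinocembrin)
Conditions: HCl (0.5 M in MeOH), rt → 35 °C; pH 7 buffer quench
Reagents that add atoms: none
Why: Acid-catalysed acetal exchange with methanol removes both phenolic MOM ethers (the 5-O-MOM assisted by the peri carbonyl); dilute methanolic HCl is the usual medium for prenylated flavanones, should be too weak to protonate the trisubstituted alkene competitively, and does not open the pyranone, so C2 is retained.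

**Step 9**
Reactants: 14 2',4',6'-trihydroxy-3'-methylacetophenone
Product: 15 1-{3-[(dimethylamino)methyl]-2,4,6-trihydroxy-5-methylphenyl}ethanone
Conditions: aq. Me2NH (1.5 equiv) and aq. CH2O (1.3 equiv) premixed in EtOH, 0 °C; then 14, 0 °C → rt
Reagents that add atoms: formaldehyde, C=O; dimethylamine, CNC
Why: Mannich aminomethylation at the only unsubstituted ring carbon of 14; adding 14 to the premixed excess reagent in the cold suppresses diarylmethane formation.

**Step 10**
Reactants: 13 (2S)-5,7-dihydroxy-6-(3-methylbut-2-enyl)-2-phenyl-2,3-dihydrochromen-4-one; 15 1-{3-[(dimethylamino)methyl]-2,4,6-trihydroxy-5-methylphenyl}ethanone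
Product: 17 (2S)-8-[(3-acetyl-2,4,6-trihydroxy-5-methylphenyl)methyl]-5,7-dihydroxy-6-(3-methylbut-2-enyl)-2-phenyl-2,3-dihydrochromen-4-one, via 2-acetyl-3,5-dihydroxy-4-methyl-6-methylidenecyclohexa-2,4-dien-1-one 16 (not isolated)
Conditions: 15 (1.3 equiv, in portions), AcOH (3 equiv), 1,4-dioxane, 70 °C, N2
Reagents that add atoms: none
Why: The protonated Mannich base loses dimethylamine (retro-Michael) to give o-quinone methide 16, which is captured in a Friedel–Crafts-type conjugate addition by C8, the only unsubstituted nucleophilic carbon of 13, while acetic acid keeps the freed amine protonated so that the flavanone never meets base and C2 is not scrambled through the chalcone.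

**Compound list**
1 | phloroglucinol | Oc1cc(O)cc(O)c1 | starting material
2 | 5-[(triisopropylsilyl)oxy]benzene-1,3-diol | CC(C)[Si](Oc1cc(O)cc(O)c1)(C(C)C)C(C)C | intermediate
3 | [3,5-bis(methoxymethoxy)phenoxy]triisopropylsilane | COCOc1cc(OCOC)cc(O[Si](C(C)C)(C(C)C)C(C)C)c1 | intermediate
4 | prenyl bromide (1-bromo-3-methylbut-2-ene) | CC(C)=CCBr | starting material
5 | {2,6-bis(methoxymethoxy)-4-[(triisopropylsilyl)oxy]phenyl}lithium | [Li]c1c(OCOC)cc(O[Si](C(C)C)(C(C)C)C(C)C)cc1OCOC | intermediate
6 | [3,5-bis(methoxymethoxy)-4-(3-methylbut-2-enyl)phenoxy]triisopropylsilane | COCOc1cc(O[Si](C(C)C)(C(C)C)C(C)C)cc(OCOC)c1CC=C(C)C | intermediate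
7 | 3,5-bis(methoxymethoxy)-4-(3-methylbut-2-enyl)phenol | COCOc1cc(O)cc(OCOC)c1CC=C(C)C | intermediate
8 | ethyl (R)-3-hydroxy-3-phenylpropanoate | CCOC(=O)C[C@@H](O)c1ccccc1 | starting material
9 | ethyl (3S)-3-[3,5-bis(methoxymethoxy)-4-(3-methylbut-2-enyl)phenoxy]-3-phenylpropanoate | CCOC(=O)C[C@H](Oc1cc(OCOC)c(CC=C(C)C)c(OCOC)c1)c1ccccc1 | intermediate
10 | (3S)-3-[3,5-bis(methoxymethoxy)-4-(3-methylbut-2-enyl)phenoxy]-3-phenylpropanoic acid | OC(=O)C[C@H](Oc1cc(OCOC)c(CC=C(C)C)c(OCOC)c1)c1ccccc1 | intermediate
11 | (3S)-3-[3,5-bis(methoxymethoxy)-4-(3-methylbut-2-enyl)phenoxy]-3-phenylpropanoyl chloride | ClC(=O)C[C@H](Oc1cc(OCOC)c(CC=C(C)C)c(OCOC)c1)c1ccccc1 | intermediate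
12 | (2S)-5,7-bis(methoxymethoxy)-6-(3-methylbut-2-enyl)-2-phenyl-2,3-dihydrochromen-4-one | COCOc1cc2O[C@H](c3ccccc3)CC(=O)c2c(OCOC)c1CC=C(C)C | intermediate
13 | (2S)-5,7-dihydroxy-6-(3-methylbut-2-enyl)-2-phenyl-2,3-dihydrochromen-4-one | CC(C)=CCc1c(O)cc2O[C@H](c3ccccc3)CC(=O)c2c1O | intermediate
14 | 2',4',6'-trihydroxy-3'-methylacetophenone | CC(=O)c1c(O)cc(O)c(C)c1O | starting material
15 | 1-{3-[(dimethylamino)methyl]-2,4,6-trihydroxy-5-methylphenyl}ethanone | CC(=O)c1c(O)c(C)c(O)c(CN(C)C)c1O | intermediate
16 | 2-acetyl-3,5-dihydroxy-4-methyl-6-methylidenecyclohexa-2,4-dien-1-one | CC(=O)C1=C(O)C(C)=C(O)C(=C)C1=O | intermediate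
17 | (2S)-8-[(3-acetyl-2,4,6-trihydroxy-5-methylphenyl)methyl]-5,7-dihydroxy-6-(3-methylbut-2-enyl)-2-phenyl-2,3-dihydrochromen-4-one | CC(=O)c1c(O)c(C)c(O)c(Cc2c(O)c(CC=C(C)C)c(O)c3c2O[C@H](c2ccccc2)CC3=O)c1O | target

Total step count: 10. Longest linear sequence: 9 (steps 1–8 and 10, from phloroglucinol); step 9 is a one-step side branch.

**Steps most likely to fail**

1. Step 7.
   - Risk: the aryloxide may undergo β-elimination from the activated acid before the ring closes. The fluoro alcohol may solvolyse the acid chloride. If the buffer is outrun, MOM groups may be lost or the ee eroded.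
   - Fallback: it sets out from 7 and 8 and returns at 12. The same C4–C4a bond is closed with reversed polarity by a Parham-type anionic cycloacylation. Phenol 7 is mono-iodinated at one of its two equivalent ortho carbons (I2, NaHCO3, THF/H2O, 0 °C) to give 2-iodo-3,5-bis(methoxymethoxy)-4-(3-methylbut-2-enyl)phenol F1. Ester 8 is converted with MeNH(OMe)·HCl and i-PrMgCl into (3R)-3-hydroxy-N-methoxy-N-methyl-3-phenylpropanamide F2. Mitsunobu coupling of the two, with inversion, gives (3S)-3-[2-iodo-3,5-bis(methoxymethoxy)-4-(3-methylbut-2-enyl)phenoxy]-N-methoxy-N-methyl-3-phenylpropanamide F3. Iodine–lithium exchange (n-BuLi, THF, −78 °C) gives the derived aryllithium F4, which adds to the N-methoxy-N-methyl amide. The chelated adduct is kept until a cold, weakly acidic quench releases 12 without exposure to base.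

2. Step 5.
   - Risk: the β-hydroxy ester may dehydrate under Mitsunobu activation. Partial leakage through a benzylic cation would lower the ee.
   - Fallback: it sets out from 7 and returns at 10, so step 6 also drops out. The acidifying ester is left out of the coupling partner. Phenol 7 is coupled under Mitsunobu conditions with commercial (R)-3-chloro-1-phenylpropan-1-ol (ClCC[C@@H](O)c1ccccc1), an alcohol class whose aryl etherification with inversion is well established. This gives 5-[(1S)-3-chloro-1-phenylpropoxy]-1,3-bis(methoxymethoxy)-2-(3-methylbut-2-enyl)benzene F5. CsOAc in DMF gives (3S)-3-[3,5-bis(methoxymethoxy)-4-(3-methylbut-2-enyl)phenoxy]-3-phenylpropyl acetate F6. K2CO3 in MeOH gives (3S)-3-[3,5-bis(methoxymethoxy)-4-(3-methylbut-2-enyl)phenoxy]-3-phenylpropan-1-ol F7. TEMPO/PhI(OAc)2 in aqueous MeCN oxidises this through (3S)-3-[3,5-bis(methoxymethoxy)-4-(3-methylbut-2-enyl)phenoxy]-3-phenylpropanal F8 to acid 10.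

3. Step 10.
   - Risk: the quinone methide precursor may self-condense by ipso substitution. The methylene bridge may exchange between the two phloroglucinol rings on prolonged heating. The quinone methide may add to the prenyl alkene in a cycloaddition. The flavanone may ring-open if free amine builds up.
   - Fallback: it sets out from 13 and 14 and returns at 17, with the roles of the partners reversed. Flavanone 13 is aminomethylated at C8 with dimethylmethyleneammonium iodide (CH2Cl2, rt, no free amine) to give (2S)-8-[(dimethylamino)methyl]-5,7-dihydroxy-6-(3-methylbut-2-enyl)-2-phenyl-2,3-dihydrochromen-4-one F9. Warming in dioxane/AcOH releases (2S)-5-hydroxy-8-methylidene-6-(3-methylbut-2-enyl)-2-phenyl-2,3-dihydrochromene-4,7-dione F10. This is trapped by the only free ring carbon of the cheap acetophenone 14, used in excess, to give 17.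

**Further compounds**
F1 | step 7 | 2-iodo-3,5-bis(methoxymethoxy)-4-(3-methylbut-2-enyl)phenol | COCOc1cc(O)c(I)c(OCOC)c1CC=C(C)C
F2 | step 7 | (3R)-3-hydroxy-N-methoxy-N-methyl-3-phenylpropanamide | CON(C)C(=O)C[C@@H](O)c1ccccc1
F3 | step 7 | (3S)-3-[2-iodo-3,5-bis(methoxymethoxy)-4-(3-methylbut-2-enyl)phenoxy]-N-methoxy-N-methyl-3-phenylpropanamide | CON(C)C(=O)C[C@H](Oc1cc(OCOC)c(CC=C(C)C)c(OCOC)c1I)c1ccccc1
F4 | step 7 | aryllithium derived from F3 (Li in place of I) | CON(C)C(=O)C[C@H](Oc1cc(OCOC)c(CC=C(C)C)c(OCOC)c1[Li])c1ccccc1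
F5 | step 5 | 5-[(1S)-3-chloro-1-phenylpropoxy]-1,3-bis(methoxymethoxy)-2-(3-methylbut-2-enyl)benzene | ClCC[C@H](Oc1cc(OCOC)c(CC=C(C)C)c(OCOC)c1)c1ccccc1
F6 | step 5 | (3S)-3-[3,5-bis(methoxymethoxy)-4-(3-methylbut-2-enyl)phenoxy]-3-phenylpropyl acetate | CC(=O)OCC[C@H](Oc1cc(OCOC)c(CC=C(C)C)c(OCOC)c1)c1ccccc1
F7 | step 5 | (3S)-3-[3,5-bis(methoxymethoxy)-4-(3-methylbut-2-enyl)phenoxy]-3-phenylpropan-1-ol | OCC[C@H](Oc1cc(OCOC)c(CC=C(C)C)c(OCOC)c1)c1ccccc1
F8 | step 5 | (3S)-3-[3,5-bis(methoxymethoxy)-4-(3-methylbut-2-enyl)phenoxy]-3-phenylpropanal | O=CC[C@H](Oc1cc(OCOC)c(CC=C(C)C)c(OCOC)c1)c1ccccc1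
F9 | step 10 | (2S)-8-[(dimethylamino)methyl]-5,7-dihydroxy-6-(3-methylbut-2-enyl)-2-phenyl-2,3-dihydrochromen-4-one | CN(C)Cc1c(O)c(CC=C(C)C)c(O)c2c1O[C@H](c1ccccc1)CC2=O
F10 | step 10 | (2S)-5-hydroxy-8-methylidene-6-(3-methylbut-2-enyl)-2-phenyl-2,3-dihydrochromene-4,7-dione | C=C1C(=O)C(CC=C(C)C)=C(O)C2=C1O[C@H](c1ccccc1)CC2=O
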